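**Retrosynthetic overview**
1. Target ⇐ the corresponding ring A aldehyde by a final NaBH4 reduction; the formyl group serves as a masked hydroxymethyl group, so no alcohol protecting group is needed.
2. Key disconnection: the depside ester C–O bond between 3-formyl-2,4-dimethoxy-6-methylbenzoic acid (ring A) and the 4-OH of unprotected β-orsellinic acid (ring B), made while a boronic acid transiently masks the salicylic acid unit.
3. Ring A acid ⇐ 3,5-dimethoxytoluene: lithiation/formylation between the methoxy groups, bromination (regiospecific by symmetry), then Br/Li exchange and carboxylation with the aldehyde protected in situ.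
4. Ring B acid ⇐ methyl β-orsellinate (atraric acid, a bulk fragrance chemical) by ester hydrolysis.
5. No ring is constructed: both benzene rings are bought intact; only a transient boron heterocycle is formed and removed in the key step.

Assumption: the target has no stereocentre and no resolvable axis, so "single enantiomer" is taken to mean the achiral compound as drawn, and no stereocontrol is needed.

**Route**

Step 1
Reactants: 1 3,5-dimethoxytoluene
Product: 3 2,6-dimethoxy-4-methylbenzaldehyde, via (2,6-dimethoxy-4-methylphenyl)lithium 2 (not isolated)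
Conditions: n-BuLi (1.2 eq.), TMEDA (1.2 eq.), THF, 0 °C → rt, 2 h; DMF (1.5 eq.), 0 °C → rt; 1 M HCl
Reagents that add atoms: N,N-dimethylformamide, CN(C)C=O
Why: Directed ortho-metalation removes the proton flanked by both methoxy groups (the most acidic, doubly coordinated site) and the aryllithium is formylated by DMF (Bouveault-type formylation); no stereocentre is formed.

Step 2
Reactants: 3 2,6-dimethoxy-4-methylbenzaldehyde
Product: 4 3-bromo-2,6-dimethoxy-4-methylbenzaldehyde
Conditions: NBS (1.02 eq.), MeCN, 0 °C → rt, dark
Reagents that add atoms: N-bromosuccinimide, O=C1CCC(=O)N1Br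
Why: Electrophilic aromatic bromination; the two free ring positions are symmetry-equivalent, each ortho/para to a methoxy group and meta to the formyl group, so only one monobromide can form.

Step 3
Reactants: 4 3-bromo-2,6-dimethoxy-4-methylbenzaldehyde
Product: 7 3-formyl-2,4-dimethoxy-6-methylbenzoic acid, via lithium α-morpholinoalkoxide 5 (not isolated), via aryllithium 6 (not isolated)
Conditions: morpholine (1.15 eq.), n-BuLi (1.1 eq.), THF, −40 °C; add 4, −40 °C, 30 min; n-BuLi (1.15 eq.), −78 °C, 20 min; CO2 (g), −78 °C → rt; 1 M HCl to pH 1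
Reagents that add atoms: carbon dioxide, O=C=O
Why: Comins-type in situ protection of the aldehyde as a lithium α-amino alkoxide, then Br/Li exchange (faster than any deprotonation at −78 °C) and carboxylation of the aryllithium; acidic work-up collapses the hemiaminal back to the aldehyde.

Step 4
Reactants: 8 methyl 2,4-dihydroxy-3,6-dimethylbenzoate (atraric acid)
Product: 9 2,4-dihydroxy-3,6-dimethylbenzoic acid (β-orsellinic acid)
Conditions: conc. H2SO4, 0 °C → 20 °C, 3 h; pour onto ice, filter cold
Reagents that add atoms: water, O
Why: Acylium-type (AAc1) hydrolysis of a di-ortho-substituted, electron-rich benzoate in cold concentrated H2SO4 (mesitoate-type hydrolysis) avoids the hot aqueous conditions under which this resorcylic acid decarboxylates.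

Step 5
Reactants: 7 3-formyl-2,4-dimethoxy-6-methylbenzoic acid; 9 2,4-dihydroxy-3,6-dimethylbenzoic acid
Product: 13 4-[(3-formyl-2,4-dimethoxy-6-methylbenzoyl)oxy]-2-hydroxy-3,6-dimethylbenzoic acid, via aroyl chloride 10 (not isolated), via cyclic phenylboronate 11 (not isolated), via boron-masked depside 12 (not isolated)
Conditions: (a) 7 (1.15 eq.), (COCl)2, DMF (cat.), CH2Cl2, 0 °C → rt, evaporate; (b) 9, PhB(OH)2 (1.0 eq.), THF–toluene, azeotropic evaporation at 40 °C (twice); (c) a + b, i-Pr2NEt (2.5 eq.), DMAP (0.3 eq.), CH2Cl2, 0 → 35 °C, 16 h; (d) THF–H2O, citric acid, rt, 30 min, then NaHCO3 extraction and cold re-acidification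
Reagents that add atoms: none
Why: Proposed new method: a protecting-group-free depside esterification with transient boron masking. PhB(OH)2 condenses with the salicylic acid unit of 9 (CO2H plus ortho-OH) to the six-membered dioxaborininone 11, which ties up the carboxyl group (no mixed anhydride, no self-acylation, no decarboxylation) and the 2-OH. The only nucleophile left is the 4-OH, made more acidic by the para acyloxyboron group and deprotonated by i-Pr2NEt; its phenoxide attacks the hindered aroyl chloride 10 (DMAP acyl transfer) to form the ester C–O bond, and the B–O bonds hydrolyse on aqueous work-up. The closest known reaction types are the transient phenylboronate masking of diols in site-selective acylation of carbohydrates, the known cyclic boronates of salicylic acid, and Fischer-type acylation of phenols by aroyl chlorides; the combination on a free dihydroxybenzoic acid has not been shown. No stereocentre is formed.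

Step 6
Reactants: 13 4-[(3-formyl-2,4-dimethoxy-6-methylbenzoyl)oxy]-2-hydroxy-3,6-dimethylbenzoic acid
Product: 14 2-hydroxy-4-{[3-(hydroxymethyl)-2,4-dimethoxy-6-methylbenzoyl]oxy}-3,6-dimethylbenzoic acid
Conditions: NaBH4 (2 eq.), THF–EtOH (4:1), −10 → 0 °C, 30 min; aq. citric acid to pH 3–4, cold
Reagents that add atoms: none
Why: Chemoselective NaBH4 reduction of the aryl aldehyde; the di-ortho-substituted aryl ester and the carboxylate are inert at 0 °C, the mild acidic work-up spares the electron-rich benzylic alcohol, and no stereocentre is formed.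

**Compound list**
1 | 3,5-dimethoxytoluene | COc1cc(C)cc(OC)c1 | starting material
2 | (2,6-dimethoxy-4-methylphenyl)lithium | [Li]c1c(OC)cc(C)cc1OC | intermediate
3 | 2,6-dimethoxy-4-methylbenzaldehyde | COc1cc(C)cc(OC)c1C=O | intermediate
4 | 3-bromo-2,6-dimethoxy-4-methylbenzaldehyde | COc1cc(C)c(Br)c(OC)c1C=O | intermediate
5 | lithium (3-bromo-2,6-dimethoxy-4-methylphenyl)(morpholin-4-yl)methanolate (racemic, transient) | COc1cc(C)c(Br)c(OC)c1C(O[Li])N1CCOCC1 | intermediate
6 | lithium (3-lithio-2,6-dimethoxy-4-methylphenyl)(morpholin-4-yl)methanolate (racemic, transient) | COc1cc(C)c([Li])c(OC)c1C(O[Li])N1CCOCC1 | intermediate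
7 | 3-formyl-2,4-dimethoxy-6-methylbenzoic acid | COc1cc(C)c(C(=O)O)c(OC)c1C=O | intermediate
8 | methyl 2,4-dihydroxy-3,6-dimethylbenzoate (atraric acid) | COC(=O)c1c(C)cc(O)c(C)c1O | starting material
9 | 2,4-dihydroxy-3,6-dimethylbenzoic acid (β-orsellinic acid) | Cc1cc(O)c(C)c(O)c1C(=O)O | intermediate
10 | 3-formyl-2,4-dimethoxy-6-methylbenzoyl chloride | COc1cc(C)c(C(=O)Cl)c(OC)c1C=O | intermediate
11 | 7-hydroxy-5,8-dimethyl-2-phenyl-4H-1,3,2-benzodioxaborinin-4-one | Cc1cc(O)c(C)c2OB(c3ccccc3)OC(=O)c12 | intermediate
12 | 5,8-dimethyl-4-oxo-2-phenyl-4H-1,3,2-benzodioxaborinin-7-yl 3-formyl-2,4-dimethoxy-6-methylbenzoate | COc1cc(C)c(C(=O)Oc2cc(C)c3C(=O)OB(c4ccccc4)Oc3c2C)c(OC)c1C=O | intermediate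
13 | 4-[(3-formyl-2,4-dimethoxy-6-methylbenzoyl)oxy]-2-hydroxy-3,6-dimethylbenzoic acid | COc1cc(C)c(C(=O)Oc2cc(C)c(C(=O)O)c(O)c2C)c(OC)c1C=O | intermediate
14 | 2-hydroxy-4-{[3-(hydroxymethyl)-2,4-dimethoxy-6-methylbenzoyl]oxy}-3,6-dimethylbenzoic acid | COc1cc(C)c(C(=O)Oc2cc(C)c(C(=O)O)c(O)c2C)c(OC)c1CO | target

**Step count**
Total: 6 steps. Longest linear sequence: 5 steps (1 → 3 → 4 → 7 → 13 → 14); the ring B branch (8 → 9) is one step and joins at step 5.

**Steps most likely to fail, with fallbacks**

Step 5 (the proposed boron-masked esterification). Possible failures are incomplete boronate formation, DMAP or phenoxide attack at the acyloxyboron carbonyl (self-condensation of ring B), or sluggish acylation by the hindered chloride. The fallback uses known chemistry, sets out from 9 (with 7) and comes back at 13. Acid 9 is alkylated selectively at the carboxylate (allyl bromide, KHCO3, DMF, rt) to give prop-2-en-1-yl 2,4-dihydroxy-3,6-dimethylbenzoate F4. F4 is coupled with 7 by the classical depside method ((CF3CO)2O, toluene, rt; the 2-OH is held by its hydrogen bond to the ester) to give prop-2-en-1-yl 4-[(3-formyl-2,4-dimethoxy-6-methylbenzoyl)oxy]-2-hydroxy-3,6-dimethylbenzoate F5. Deallylation with Pd(PPh3)4 (cat.) and TolSO2Na in THF–MeOH at rt then gives 13.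

Step 3 (one-pot masked Br/Li exchange and carboxylation). Possible failures are incomplete masking, leading to butyl addition to the aldehyde, or benzylic metalation. The fallback sets out from 4 and comes back at 7, using a discrete, isolable protecting group. Acetalisation (ethylene glycol, TsOH cat., toluene, Dean–Stark) gives 2-(3-bromo-2,6-dimethoxy-4-methylphenyl)-1,3-dioxolane F1. Br/Li exchange (n-BuLi, THF, −78 °C) and CO2 give 3-(1,3-dioxolan-2-yl)-2,4-dimethoxy-6-methylbenzoic acid F2. Aqueous HCl/THF at rt removes the acetal to give 7.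

Step 4 (hydrolysis of a hindered ester of a decarboxylation-prone acid). Possible failures are decarboxylation or ring sulfonation. The fallback sets out from 8 and comes back at 9, and turns the side reaction into the route. Compound 8 is saponified and fully decarboxylated (aq. NaOH, reflux, then acidify and warm) to 2,5-dimethylbenzene-1,3-diol F3, which is also commercial. Kolbe–Schmitt carboxylation (KHCO3, CO2 1 atm, glycerol, 110 °C; cold acidification) then gives 9; the two free ring positions are equivalent and ortho to OH, so only one acid can form.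

**Further compounds**
F1 | step 3 | 2-(3-bromo-2,6-dimethoxy-4-methylphenyl)-1,3-dioxolane | COc1cc(C)c(Br)c(OC)c1C1OCCO1
F2 | step 3 | 3-(1,3-dioxolan-2-yl)-2,4-dimethoxy-6-methylbenzoic acid | COc1cc(C)c(C(=O)O)c(OC)c1C1OCCO1
F3 | step 4 | 2,5-dimethylbenzene-1,3-diol | Cc1cc(O)c(C)c(O)c1
F4 | step 5 | prop-2-en-1-yl 2,4-dihydroxy-3,6-dimethylbenzoate | C=CCOC(=O)c1c(C)cc(O)c(C)c1O
F5 | step 5 | prop-2-en-1-yl 4-[(3-formyl-2,4-dimethoxy-6-methylbenzoyl)oxy]-2-hydroxy-3,6-dimethylbenzoate | COc1cc(C)c(C(=O)Oc2cc(C)c(C(=O)OCC=C)c(O)c2C)c(OC)c1C=O
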